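The readings were generated by integration for an exercise, noise included.

The cedar run had 28.4 % of its substrate as target at 25.0 min, and I began from the leftover, the 71.6 % of the charge that the readings did not show. Theta looked nearly like cedar, 75 °C against 70 °C, yet it carried twice the second nucleophile.

common to all: substrate 0.10 M
- cedar: first nucleophile 0.20 M; second nucleophile 0.075 M; temperature 70 °C; run made earlier
- oak: first nucleophile 0.20 M; second nucleophile 0.11 M; temperature 88 °C; run made earlier
- zeta: first nucleophile 0.200 M; second nucleophile 0.150 M; temperature 100 °C; time 8.0 min
- theta: first nucleophile 0.200 M; second nucleophile 0.150 M; temperature 75 °C; time 8.0 min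

| run | time / min | target / % |
|---|---|---|
| cedar | 6.00 | 7.9 |
| cedar | 12.0 | 15.3 |
| cedar | 20.0 | 23.8 |
| cedar | 25.0 | 28.4 |
| oak | 0.833 | 5.1 |
| oak | 2.00 | 14.4 |
| oak | 4.00 | 29.4 |
| oak | 5.00 | 35.4 |
| oak | 10.0 | 55.9 |

(readings scatter by 0.5 percentage points)

* which flask leads in amount of target, in percent of the substrate charged ("all alike" within 1.5 percentage points) (zeta / theta / all alike)
* how much target is there at the end, in percent of the substrate charged: zeta
* how much target is there at the end, in percent of the substrate charged: theta



Oak's target rose more slowly up to 0.833 min than from 2.00 min to 4.00 min. So I supposed that substrate first becomes an intermediate, and that each intermediate meets a fork: first nucleophile turns it into target, while second nucleophile takes it elsewhere. Taking the two nucleophiles as equally quick, I carried the capture share, the first nucleophile's fraction of both nucleophiles as charged72.7 %57.1 %. It was 72.7 % in cedar but 57.1 % in theta and zeta.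

Cedar's leftover gave a clock, the logarithm of one over the leftover, per minute: 0.0134 /min. Oak's last reading gave 0.0819 /min. Interpolating to theta's temperature gave 0.0221 /min, and scaling by the two shares put theta at 12.7 % after 8.0 min. I took zeta's whole substrate through the fork in that time, so my figure for zeta was 57.1 %, well ahead of theta.

The forecast also named zeta, but it gave 81 % (68 % to 89 %) for zeta and 17 % (15 % to 19.5 %) for theta, both higher than mine. Its grounds were that the runs looked limited by the first step, with cedar's target showing “no dependence on the second nucleophile”.

Zeta gave 65.0 % and theta 13.6 %, so zeta led.

    second nucleophile → decomposed reagent (k = 0.0410 /s, Ea = 95.0 kJ/mol)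
    2 first nucleophile → homo dimer (k = 0.0520 /M/s, Ea = 63.0 kJ/mol)
    second nucleophile + intermediate → other capture product (k = 16.0 /M/s, Ea = 62.0 kJ/mol)
    intermediate → solvolysis product (k = 0.0480 /s, Ea = 109 kJ/mol)
    first nucleophile + intermediate → target (k = 7.30 /M/s, Ea = 41.0 kJ/mol)
    substrate → intermediate (k = 0.00780 /s, Ea = 114 kJ/mol)
    (constants at 100 °C)

The main reason for zeta's 65.0 % of target was the passing of second nucleophile into decomposed reagent: the same flask without that step gives 20.8 %. Zeta's second nucleophile stood at 0 % of its charge by 4.00 min, and its two capture products split 78.9 % to target at the end, above the 57.1 % I had reckoned from the charges. The neighbouring flask, theta with 0.060 M of second nucleophile, has a capture share of 76.9 %, and its target took 78.1 % of the two products.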